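**Strategy.** The C9–C13 segment (oxygen on C9, C11, C12 and C13, C10 a methylene) is read as a 4-deoxy-D-mannose: on a pyran ring O9–C9–C10–C11–C12–C13 the C8 branch, O11 and O12 are all cis. The key step builds this ring by a catalytic enantioselective inverse-electron-demand hetero-Diels–Alder reaction between a 4-benzyloxy-2-oxobutenoate (O9, C8–C11) and (Z)-2-methoxyvinyl acetate (C12, C13); it forms C11–C12 and O9–C13 and sets C11 and C12 in one event. Hydrogenation then relays C9, and chelation-controlled alkynylation of the opened lactol relays C13. A 1,5-anti aldol adds the C1–C6 ketone, an L-fucal-derived trienyl iodide is esterified, and a double Stille coupling closes the 26-membered ring.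

Key step: step 3

Remark on numbering: atoms carry the macrolide numbering (C1 lactone carbonyl, C2–C13 polyol, C14–C23 pentaene with the methyl on C14, C24 carbinol, C25 lactone carbinol, C26 methyl, C1'–C6' side chain); "as in the target" means the spatial arrangement of the target at that atom. TBS = tert-butyldimethylsilyl, NAP = 2-naphthylmethyl.
Remark on the chemistry (assumption): the sense of induction in step 3 is taken to be that of the D-manno series known for this catalyst type with the (S,S)-ligand; if the opposite sense were found, the mirror-image ligand would be used.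

Step 1
Reactants: 1 benzyl vinyl ether; 2 ethyl chlorooxoacetate
Product: 3 ethyl (E)-4-(benzyloxy)-2-oxobut-3-enoate
Conditions: pyridine, CH2Cl2, 0 °C → rt
Reagents that add atoms: none
Why: C-acylation of the enol ether followed by loss of HCl (acylation–elimination of a vinyl ether) should give the β-alkoxy enone in its more stable (E)-form.

Step 2
Reactants: 4 1,1,2-trimethoxyethane
Product: 6 (Z)-2-methoxyvinyl acetate, via methoxyacetaldehyde 5 (not isolated)
Conditions: aq. H2SO4 (cat.), 60 °C; then Ac2O, KOAc, 120 °C; fractional distillation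
Reagents that add atoms: water, O; acetic anhydride, CC(=O)OC(C)=O
Why: acetal hydrolysis followed by enol acetylation of the aldehyde should give the 1,2-dioxygenated alkene, whose (Z)-isomer is favoured by the cis effect and is separated by distillation.

Step 3
Reactants: 3 ethyl (E)-4-(benzyloxy)-2-oxobut-3-enoate; 6 (Z)-2-methoxyvinyl acetate
Product: 7 ethyl (4S,5S,6R)-5-acetoxy-4-benzyloxy-6-methoxy-5,6-dihydro-4H-pyran-2-carboxylate
Conditions: Cu(OTf)2 (10 mol %), 2,2'-(propane-2,2-diyl)bis[(4S)-4-tert-butyl-4,5-dihydrooxazole] (11 mol %), 3 Å molecular sieves, THF, −40 °C → rt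
Reagents that add atoms: none
Why: The divalent copper–bis(oxazoline) complex chelates the ketone and ester oxygens of 3 and lowers the LUMO of the 1-oxadiene, which should react with the electron-rich alkene 6 in a concerted, asynchronous inverse-electron-demand hetero-Diels–Alder reaction in which C11–C12 forms ahead of O9–C13. The closest known reaction type is the copper–bis(oxazoline)-catalysed [4+2] cycloaddition of γ-alkoxy-β,γ-unsaturated α-keto esters with enol ethers, as used for de novo carbohydrate synthesis. The 5,6-dihydro-4H-pyran ring (O9, C9, C10, C11, C12, C13) is closed by suprafacial [4+2] cycloaddition, the C11–C12 and O9–C13 bonds forming in the same event. C11 is fixed by the catalyst, whose tert-butyl groups shield one face of the chelated oxadiene; C12 and the temporary acetal centre C13 are fixed relative to each other by the retained (Z)-geometry of 6 and relative to C11 by the endo approach of the alkoxy group, so that OBn, OAc and OMe should all be cis. The step needs regioselectivity, secured by the stronger donor OMe, which makes the acetoxy-bearing carbon of 6 the nucleophilic terminus that attacks C11, and it needs endo and facial selectivity, secured by the endo preference of enol ethers in this cycloaddition and by the C2-symmetric ligand.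

Step 4
Reactants: 7 ethyl (4S,5S,6R)-5-acetoxy-4-benzyloxy-6-methoxy-5,6-dihydro-4H-pyran-2-carboxylate
Product: 8 ethyl (methyl 2-O-acetyl-4-deoxy-β-D-lyxo-hexopyranosid)uronate
Conditions: H2 (1 atm), 10% Pd/C, EtOAc then EtOH, rt
Reagents that add atoms: none
Why: heterogeneous hydrogenation should deliver hydrogen to C9=C10 from the face opposite the three cis substituents, which sets C9 with the ester cis to O11 and O12, while the benzyl ether is removed by hydrogenolysis.

Step 5
Reactants: 8 ethyl (methyl 2-O-acetyl-4-deoxy-β-D-lyxo-hexopyranosid)uronate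
Product: 9 ethyl (methyl 4-deoxy-β-D-lyxo-hexopyranosid)uronate
Conditions: K2CO3 (cat.), EtOH, 0 °C → rt
Reagents that add atoms: none
Why: base-catalysed transesterification removes the acetate, and ethanol as solvent keeps the ethyl ester unchanged.

Step 6
Reactants: 9 ethyl (methyl 4-deoxy-β-D-lyxo-hexopyranosid)uronate
Product: 10 ethyl [methyl 4-deoxy-2,3-di-O-(2-naphthylmethyl)-β-D-lyxo-hexopyranosid]uronate
Conditions: NaH, 2-(bromomethyl)naphthalene, Bu4NI (cat.), DMF, 0 °C
Reagents that add atoms: 2-(bromomethyl)naphthalene, BrCc1ccc2ccccc2c1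
Why: Williamson etherification should give two acid-stable, chelating and oxidatively removable ethers, and the equatorial ester at C9 is the thermodynamic epimer, so any enolisation should return the same configuration.

Step 7
Reactants: 10 ethyl [methyl 4-deoxy-2,3-di-O-(2-naphthylmethyl)-β-D-lyxo-hexopyranosid]uronate
Product: 11 methyl 4-deoxy-2,3-di-O-(2-naphthylmethyl)-β-D-lyxo-hexodialdo-1,5-pyranoside
Conditions: iBu2AlH (1.1 equiv), CH2Cl2, −78 °C
Reagents that add atoms: none
Why: partial reduction of the α-alkoxy ester should stop at the aldehyde because the aluminium hemiacetal is stable at low temperature.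

Step 8
Reactants: 11 methyl 4-deoxy-2,3-di-O-(2-naphthylmethyl)-β-D-lyxo-hexodialdo-1,5-pyranoside
Product: 12 methyl 4,6,7-trideoxy-2,3-di-O-(2-naphthylmethyl)-β-D-lyxo-hept-6-enopyranoside
Conditions: Ph3PCH3Br, KN(SiMe3)2, THF, −78 → 0 °C
Reagents that add atoms: methyltriphenylphosphonium bromide, C[P+](c1ccccc1)(c1ccccc1)c1ccccc1.[Br-]
Why: Wittig methylenation installs C7 as a vinyl carbon, a group that should survive the acidic and organometallic steps that follow.

Step 9
Reactants: 12 methyl 4,6,7-trideoxy-2,3-di-O-(2-naphthylmethyl)-β-D-lyxo-hept-6-enopyranoside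
Product: 13 4,6,7-trideoxy-2,3-di-O-(2-naphthylmethyl)-D-lyxo-hept-6-enopyranose (lactol; both anomers)
Conditions: 2 M aq. HCl, 1,4-dioxane, 70 °C
Reagents that add atoms: water, O
Why: acid-catalysed glycoside hydrolysis through the oxocarbenium ion should free the C13 hemiacetal, with the arylmethyl ethers and the alkene stable to aqueous acid.

Step 10
Reactants: 13 4,6,7-trideoxy-2,3-di-O-(2-naphthylmethyl)-D-lyxo-hept-6-enopyranose
Product: 14 C7–C15 enyne diol: 4,5-bis(2-naphthylmethoxy)non-8-en-1-yne-3,7-diol (free OH at C9 and C13; C9, C11, C12, C13 as in the target)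
Conditions: HC≡CMgBr (5 equiv), THF, 0 °C → rt
Reagents that add atoms: ethynylmagnesium bromide, C#C[Mg]Br
Why: Grignard addition to the ring-opened aldehyde should proceed under Cram chelate control (magnesium bridging C13=O and O12, reinforced by O11), so that the new C13 carbinol is syn to O12 and anti to O11.

Step 11
Reactants: 14 C7–C15 enyne diol with NAP ethers at C11 and C12
Product: 15 non-8-en-1-yne-3,4,5,7-tetraol (C9, C11, C12, C13 as in the target)
Conditions: DDQ (3 equiv), CH2Cl2/pH 7 buffer (10:1), 0 °C → rt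
Reagents that add atoms: none
Why: oxidative cleavage of the 2-naphthylmethyl ethers by hydride abstraction and hydrolysis should leave the alkyne and the alkene untouched.

Step 12
Reactants: 15 non-8-en-1-yne-3,4,5,7-tetraol
Product: 16 3,4,5,7-tetrakis(tert-butyldimethylsilyloxy)non-8-en-1-yne (TBS ethers at C9, C11, C12, C13)
Conditions: TBSOTf (6 equiv), 2,6-lutidine, CH2Cl2, 0 → 40 °C
Reagents that add atoms: tert-butyldimethylsilyl triflate, CC(C)(C)[Si](C)(C)OS(=O)(=O)C(F)(F)F
Why: exhaustive silylation with the reactive triflate installs the fluoride-labile groups that are kept to the end.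

Step 13
Reactants: 16 3,4,5,7-tetrakis(tert-butyldimethylsilyloxy)non-8-en-1-yne
Product: 18 (E)-vinyl iodide: 1-iodo-2-methyl-3,4,5,7-tetrakis(tert-butyldimethylsilyloxy)nona-1,8-diene, via alkenyldimethylalane 17 (not isolated)
Conditions: Me3Al (3 equiv), Cp2ZrCl2 (25 mol %), H2O (1 equiv), CH2Cl2, −23 °C; then I2, THF, −30 °C
Reagents that add atoms: trimethylaluminium, C[Al](C)C; iodine, II
Why: Negishi carboalumination adds methyl (to C14) and aluminium (to C15) syn across the terminal alkyne, and iodinolysis with retention should give the (E)-C14=C15 iodide, the monosubstituted alkene reacting much more slowly.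

Step 14
Reactants: 18 (E)-vinyl iodide with terminal vinyl group
Product: 20 primary alcohol: 9-iodo-8-methyl-3,5,6,7-tetrakis(tert-butyldimethylsilyloxy)non-8-en-1-ol (C7 hydroxyl), via B-alkyl-9-borabicyclononane 19 (not isolated)
Conditions: 9-BBN, THF, 0 °C → rt; then H2O2, aq. NaOH, 0 °C
Reagents that add atoms: 9-borabicyclo[3.3.1]nonane, B1C2CCCC1CCC2 (atoms kept only in 19); hydrogen peroxide, OO
Why: hydroboration–oxidation with the bulky borane should functionalise only the monosubstituted alkene, anti-Markovnikov, and leave the trisubstituted iodoalkene alone.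

Step 15
Reactants: 20 C7 primary alcohol
Product: 21 C7 aldehyde: 9-iodo-8-methyl-3,5,6,7-tetrakis(tert-butyldimethylsilyloxy)non-8-enal
Conditions: Dess–Martin periodinane, NaHCO3, CH2Cl2, rt
Reagents that add atoms: none
Why: Dess–Martin oxidation is mild and buffered, so the β-silyloxy aldehyde should form without elimination.

Step 16
Reactants: 22 3-(tert-butyldimethylsilyloxy)propan-1-ol
Product: 23 3-(tert-butyldimethylsilyloxy)propanoic acid
Conditions: TEMPO (cat.), PhI(OAc)2, MeCN/H2O, rt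
Reagents that add atoms: water, O
Why: oxoammonium-mediated oxidation of the primary alcohol through the aldehyde hydrate should give the acid without loss of the silyl ether.

Step 17
Reactants: 23 3-(tert-butyldimethylsilyloxy)propanoic acid; 24 (R)-4-benzyloxazolidin-2-one
Product: 26 (R)-4-benzyl-3-[3-(tert-butyldimethylsilyloxy)propanoyl]oxazolidin-2-one, via mixed pivalic anhydride 25 (not isolated)
Conditions: PivCl, Et3N, THF, −20 °C; then 24, LiCl, rt
Reagents that add atoms: pivaloyl chloride, CC(C)(C)C(=O)Cl (atoms kept only in 25)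
Why: N-acylation of the oxazolidinone through the mixed anhydride is regioselective because the hindered pivaloyl carbonyl is not attacked.

Step 18
Reactants: 26 (R)-4-benzyl-3-[3-(tert-butyldimethylsilyloxy)propanoyl]oxazolidin-2-one; 27 hexanal
Product: 29 (R)-4-benzyl-3-[(2R,3S)-2-(tert-butyldimethylsilyloxymethyl)-3-hydroxyoctanoyl]oxazolidin-2-one, via (Z)-dibutylboron enolate 28 (not isolated)
Conditions: Bu2BOTf, iPr2NEt, CH2Cl2, −78 → 0 °C; then 27, −78 → 0 °C; pH 7 buffer, MeOH, H2O2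
Reagents that add atoms: dibutylboron triflate, CCCCB(CCCC)OS(=O)(=O)C(F)(F)F (atoms kept only in 28)
Why: the Evans syn aldol reaction of the (Z)-boron enolate through a chair Zimmerman–Traxler transition state, with the face chosen by the (R)-auxiliary, should set C2 and C1' (imide carbonyl = C3).

Step 19
Reactants: 29 Evans syn aldol adduct
Product: 30 (2R,3S)-2-(tert-butyldimethylsilyloxymethyl)-3-hydroxy-N-methoxy-N-methyloctanamide
Conditions: MeNH(OMe)·HCl, AlMe3, THF, 0 °C
Reagents that add atoms: N,O-dimethylhydroxylamine hydrochloride, CNOC.Cl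
Why: aluminium amide transamidation, assisted by the free β-hydroxyl, should cleave the auxiliary cleanly to the Weinreb amide.

Step 20
Reactants: 30 Weinreb amide
Product: 31 (5R,6S)-5-(tert-butyldimethylsilyloxymethyl)-6-hydroxy-2-methylundec-1-en-4-one
Conditions: CH2=C(CH3)CH2MgCl (3 equiv), THF, −78 → −20 °C; cold aq. NH4Cl
Reagents that add atoms: 2-methylallylmagnesium chloride, CC(=C)C[Mg]Cl
Why: Weinreb ketone synthesis should stop at the ketone through the chelated tetrahedral intermediate, and a cold neutral quench keeps the β,γ-unsaturated ketone out of conjugation.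

Step 21
Reactants: 31 β-hydroxy ketone
Product: 32 (4R,5R,6S)-5-(tert-butyldimethylsilyloxymethyl)-2-methylundec-1-ene-4,6-diol
Conditions: Et2BOMe, NaBH4, THF/MeOH (4:1), −78 °C; AcOH, then MeOH azeotrope
Reagents that add atoms: none
Why: Narasaka–Prasad reduction through the six-membered boron chelate with axial hydride delivery should set C3 syn to the C1' hydroxyl.

Step 22
Reactants: 32 syn-1,3-diol
Product: 33 4-methoxybenzylidene acetal of 32 (2,4,5,6-all-cis 1,3-dioxane across O1' and O3)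
Conditions: 4-MeOC6H4CH(OMe)2, PPTS (cat.), CH2Cl2, rt
Reagents that add atoms: 4-methoxybenzaldehyde dimethyl acetal, COC(OC)c1ccc(OC)cc1
Why: acid-catalysed transacetalisation of the syn-1,3-diol gives the dioxane with the aryl group equatorial under thermodynamic control and turns O3 into the alkyl-type β-oxygen needed for step 24.

Step 23
Reactants: 33 acetal with 2-methylallyl group
Product: 34 methyl ketone: 1-[dioxan-4-yl]propan-2-one (C6 methyl, C5 ketone, C4 methylene on the acetal of step 22)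
Conditions: OsO4 (cat.), NaIO4, 2,6-lutidine, 1,4-dioxane/H2O, rt
Reagents that add atoms: sodium periodate, [Na+].[O-]I(=O)(=O)=O
Why: Lemieux–Johnson dihydroxylation–glycol cleavage of the 1,1-disubstituted alkene should unveil the C5 methyl ketone under conditions that spare the acetal.

Step 24
Reactants: 34 C1–C6 methyl ketone; 21 C7 aldehyde
Product: 36 aldol adduct (C7 hydroxyl as in the target; C5 ketone; C1'/C3 acetal; C1 primary TBS ether; C15 iodide), via dibutylboron enolate 35 (not isolated)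
Conditions: 34 (1.3 equiv), Bu2BOTf, iPr2NEt, Et2O, −78 °C; then 21, −78 °C; pH 7 buffer, MeOH, H2O2, 0 °C
Reagents that add atoms: dibutylboron triflate, CCCCB(CCCC)OS(=O)(=O)C(F)(F)F (atoms kept only in 35)
Why: the boron aldol reaction of a β-alkoxy methyl ketone should show 1,5-anti induction from the acetal oxygen O3, which sets C7 anti to C3.

Step 25
Reactants: 36 β-hydroxy ketone
Product: 37 C5/C7 syn-diol
Conditions: Et2BOMe, NaBH4, THF/MeOH (4:1), −78 °C; AcOH, then MeOH azeotrope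
Reagents that add atoms: none
Why: Narasaka–Prasad reduction through the boron chelate should set C5 syn to the C7 hydroxyl.

Step 26
Reactants: 37 C5/C7 syn-diol
Product: 38 bis-TBS ether at C5 and C7
Conditions: TBSOTf, 2,6-lutidine, CH2Cl2, −78 → 0 °C
Reagents that add atoms: tert-butyldimethylsilyl triflate, CC(C)(C)[Si](C)(C)OS(=O)(=O)C(F)(F)F
Why: silylation of the two secondary hydroxyls under buffered conditions should leave the acetal intact.

Step 27
Reactants: 38 fully protected C1–C15 chain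
Product: 39 triol (free OH at C1, C1' and C3; six secondary TBS ethers retained)
Conditions: CSA (0.2 equiv), MeOH/CH2Cl2 (1:1), 0 °C
Reagents that add atoms: none
Why: acid-catalysed methanolysis should remove the 4-methoxybenzylidene acetal and the primary silyl ether, both far more labile than the secondary TBS ethers.

Step 28
Reactants: 39 triol
Product: 40 C1 carboxylic acid with free C1' and C3 hydroxyls
Conditions: TEMPO (cat.), PhI(OAc)2, MeCN/pH 7 buffer (1:1), rt
Reagents that add atoms: water, O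
Why: the oxoammonium oxidation is selective for the primary alcohol, taking it to the acid through the aldehyde hydrate while the two 1,3-related secondary hydroxyls stay.

Step 29
Reactants: 40 dihydroxy acid
Product: 42 C1 acid with TBS ethers at C1' and C3, via silyl ester 41 (not isolated)
Conditions: TBSOTf (5 equiv), 2,6-lutidine, CH2Cl2, 0 °C; then K2CO3, MeOH/THF/H2O, rt
Reagents that add atoms: tert-butyldimethylsilyl triflate, CC(C)(C)[Si](C)(C)OS(=O)(=O)C(F)(F)F
Why: persilylation followed by selective hydrolysis of the labile silyl ester should give the free acid with all secondary hydroxyls protected.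

Step 30
Reactants: 43 3,4-di-O-acetyl-L-fucal
Product: 44 L-fucal
Conditions: K2CO3 (cat.), MeOH, rt
Reagents that add atoms: none
Why: Zemplén-type transesterification removes both acetates and leaves the glycal, which brings C24 and C25 from the chiral pool.

Step 31
Reactants: 44 L-fucal
Product: 45 3-O-acetyl-L-fucal
Conditions: AcCl (1.05 equiv), 2,4,6-collidine, CH2Cl2, −40 °C
Reagents that add atoms: acetyl chloride, CC(=O)Cl
Why: kinetic acylation should prefer the allylic, pseudo-equatorial 3-hydroxyl over the axial 4-hydroxyl.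

Step 32
Reactants: 45 3-O-acetyl-L-fucal
Product: 46 3-O-acetyl-4-O-(tert-butyldimethylsilyl)-L-fucal
Conditions: TBSOTf, 2,6-lutidine, CH2Cl2, −78 → 0 °C
Reagents that add atoms: tert-butyldimethylsilyl triflate, CC(C)(C)[Si](C)(C)OS(=O)(=O)C(F)(F)F
Why: silylation of the remaining hydroxyl (the future O24) at low temperature should outrun acetyl migration.

Step 33
Reactants: 46 3-O-acetyl-4-O-(tert-butyldimethylsilyl)-L-fucal
Product: 47 (2E,4S,5S)-4-(tert-butyldimethylsilyloxy)-5-hydroxyhex-2-enal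
Conditions: HgSO4 (cat.), 5 mM aq. H2SO4, THF, rt
Reagents that add atoms: water, O
Why: Perlin hydrolysis (hydroxymercuration of the glycal, ring opening and elimination of the 3-acetate) should give the (E)-enal with the ring oxygen released as the free C25 hydroxyl.

Step 34
Reactants: 47 (2E,4S,5S)-4-(tert-butyldimethylsilyloxy)-5-hydroxyhex-2-enal
Product: 48 (2E,4E,6S,7S)-6-(tert-butyldimethylsilyloxy)-7-hydroxyocta-2,4-dienal
Conditions: Ph3P=CHCHO (1.1 equiv), toluene, 60 °C
Reagents that add atoms: (triphenylphosphoranylidene)acetaldehyde, O=CC=P(c1ccccc1)(c1ccccc1)c1ccccc1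
Why: Wittig reaction with the stabilised ylide should give the (E)-C20=C21 bond under neutral conditions that tolerate the free hydroxyl.

Step 35
Reactants: 48 (2E,4E,6S,7S)-6-(tert-butyldimethylsilyloxy)-7-hydroxyocta-2,4-dienal
Product: 49 (2S,3S,4E,6E,8E)-3-(tert-butyldimethylsilyloxy)-9-iodonona-4,6,8-trien-2-ol
Conditions: CrCl2 (6 equiv), CHI3 (2 equiv), THF, 0 °C, dark
Reagents that add atoms: iodoform, IC(I)I
Why: Takai olefination through the geminal dichromium species should give the (E)-C18=C19 iodide and tolerates the free hydroxyl.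

Step 36
Reactants: 42 C1 acid with C15 iodide; 49 trienyl iodide alcohol
Product: 51 seco ester diiodide (C1–O25 ester; iodides at C15 and C18), via mixed 2,4,6-trichlorobenzoic anhydride 50 (not isolated)
Conditions: 2,4,6-Cl3C6H2COCl, Et3N, THF, rt; then 49 (1.5 equiv), DMAP, toluene, rt → 40 °C
Reagents that add atoms: 2,4,6-trichlorobenzoyl chloride, O=C(Cl)c1c(Cl)cc(Cl)cc1Cl (atoms kept only in 50)
Why: Yamaguchi esterification acylates the secondary C25 hydroxyl through the acylpyridinium ion without touching the stereocentre, so C25 keeps its configuration.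

Step 37
Reactants: 51 seco ester diiodide; 52 (E)-1,2-bis(tributylstannyl)ethene
Product: 53 nona-TBS ether of the target macrolide
Conditions: PdCl2(MeCN)2 (20 mol %), iPr2NEt, DMF/THF (1:1), 0.002 M, rt, dark
Reagents that add atoms: none
Why: a double Stille coupling ("stitching"), first intermolecular at the unhindered trienyl iodide and then ring-closing at C15, should insert C16–C17 with retention of all alkene geometries and close the 26-membered ring.

Step 38
Reactants: 53 nona-TBS ether of the target macrolide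
Product: 54 target macrolide CNP0296784.1
Conditions: HF·pyridine, pyridine, THF, 0 °C → rt, dark
Reagents that add atoms: none
Why: buffered fluoride-mediated global desilylation should free all nine hydroxyls without acid-induced ionisation of the allylic C13 and C24 carbinols or opening of the lactone.

**Compound list**

1 | benzyl vinyl ether | C=COCc1ccccc1 | starting material
2 | ethyl chlorooxoacetate | CCOC(=O)C(=O)Cl | starting material
3 | ethyl (E)-4-(benzyloxy)-2-oxobut-3-enoate | CCOC(=O)C(=O)/C=C/OCc1ccccc1 | intermediate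
4 | 1,1,2-trimethoxyethane | COCC(OC)OC | starting material
5 | methoxyacetaldehyde | COCC=O | intermediate
6 | (Z)-2-methoxyvinyl acetate | CO/C=C\OC(C)=O | intermediate
7 | ethyl (4S,5S,6R)-5-acetoxy-4-benzyloxy-6-methoxy-5,6-dihydro-4H-pyran-2-carboxylate | CO[C@H]1[C@@H](OC(C)=O)[C@@H](OCc2ccccc2)C=C(O1)C(=O)OCC | intermediate
8 | ethyl (methyl 2-O-acetyl-4-deoxy-β-D-lyxo-hexopyranosid)uronate (all-cis tetrahydropyran) | CO[C@H]1[C@@H](OC(C)=O)[C@@H](O)C[C@H](O1)C(=O)OCC | intermediate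
9 | ethyl (methyl 4-deoxy-β-D-lyxo-hexopyranosid)uronate | CO[C@H]1[C@@H](O)[C@@H](O)C[C@H](O1)C(=O)OCC | intermediate
10 | ethyl [methyl 4-deoxy-2,3-di-O-(2-naphthylmethyl)-β-D-lyxo-hexopyranosid]uronate | CO[C@H]1[C@@H](OCc2ccc3ccccc3c2)[C@@H](OCc2ccc3ccccc3c2)C[C@H](O1)C(=O)OCC | intermediate
11 | methyl 4-deoxy-2,3-di-O-(2-naphthylmethyl)-β-D-lyxo-hexodialdo-1,5-pyranoside | CO[C@H]1[C@@H](OCc2ccc3ccccc3c2)[C@@H](OCc2ccc3ccccc3c2)C[C@H](O1)C=O | intermediate
12 | methyl 4,6,7-trideoxy-2,3-di-O-(2-naphthylmethyl)-β-D-lyxo-hept-6-enopyranoside | CO[C@H]1[C@@H](OCc2ccc3ccccc3c2)[C@@H](OCc2ccc3ccccc3c2)C[C@H](O1)C=C | intermediate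
13 | 4,6,7-trideoxy-2,3-di-O-(2-naphthylmethyl)-D-lyxo-hept-6-enopyranose (lactol, both anomers) | OC1[C@@H](OCc2ccc3ccccc3c2)[C@@H](OCc2ccc3ccccc3c2)C[C@H](O1)C=C | intermediate
14 | 4,5-bis(2-naphthylmethoxy)non-8-en-1-yne-3,7-diol (C7–C15 unit; C9, C11, C12, C13 as in the target) | C#C[C@H](O)[C@@H](OCc1ccc2ccccc2c1)[C@@H](OCc1ccc2ccccc2c1)C[C@H](O)C=C | intermediate
15 | (3S,4S,5S,7S)-non-8-en-1-yne-3,4,5,7-tetraol | C#C[C@H](O)[C@@H](O)[C@@H](O)C[C@H](O)C=C | intermediate
16 | (3S,4S,5S,7S)-3,4,5,7-tetrakis(tert-butyldimethylsilyloxy)non-8-en-1-yne | C#C[C@H](O[Si](C)(C)C(C)(C)C)[C@@H](O[Si](C)(C)C(C)(C)C)[C@@H](O[Si](C)(C)C(C)(C)C)C[C@H](O[Si](C)(C)C(C)(C)C)C=C | intermediate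
17 | (E)-alkenyldimethylalane from 16 (Al on C15, methyl on C14) | C[Al](C)/C=C(\C)[C@H](O[Si](C)(C)C(C)(C)C)[C@@H](O[Si](C)(C)C(C)(C)C)[C@@H](O[Si](C)(C)C(C)(C)C)C[C@H](O[Si](C)(C)C(C)(C)C)C=C | intermediate
18 | (E)-1-iodo-2-methyl-3,4,5,7-tetrakis(tert-butyldimethylsilyloxy)nona-1,8-diene (C7–C15; stereocentres as in the target) | I/C=C(\C)[C@H](O[Si](C)(C)C(C)(C)C)[C@@H](O[Si](C)(C)C(C)(C)C)[C@@H](O[Si](C)(C)C(C)(C)C)C[C@H](O[Si](C)(C)C(C)(C)C)C=C | intermediate
19 | B-alkyl-9-borabicyclo[3.3.1]nonane from 18 (boron on C7) | I/C=C(\C)[C@H](O[Si](C)(C)C(C)(C)C)[C@@H](O[Si](C)(C)C(C)(C)C)[C@@H](O[Si](C)(C)C(C)(C)C)C[C@H](O[Si](C)(C)C(C)(C)C)CCB1C2CCCC1CCC2 | intermediate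
20 | (E)-9-iodo-8-methyl-3,5,6,7-tetrakis(tert-butyldimethylsilyloxy)non-8-en-1-ol (C7 alcohol; stereocentres as in the target) | I/C=C(\C)[C@H](O[Si](C)(C)C(C)(C)C)[C@@H](O[Si](C)(C)C(C)(C)C)[C@@H](O[Si](C)(C)C(C)(C)C)C[C@H](O[Si](C)(C)C(C)(C)C)CCO | intermediate
21 | (E)-9-iodo-8-methyl-3,5,6,7-tetrakis(tert-butyldimethylsilyloxy)non-8-enal (C7 aldehyde) | I/C=C(\C)[C@H](O[Si](C)(C)C(C)(C)C)[C@@H](O[Si](C)(C)C(C)(C)C)[C@@H](O[Si](C)(C)C(C)(C)C)C[C@H](O[Si](C)(C)C(C)(C)C)CC=O | intermediate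
22 | 3-(tert-butyldimethylsilyloxy)propan-1-ol | CC(C)(C)[Si](C)(C)OCCCO | starting material
23 | 3-(tert-butyldimethylsilyloxy)propanoic acid | CC(C)(C)[Si](C)(C)OCCC(=O)O | intermediate
24 | (R)-4-benzyloxazolidin-2-one | O=C1N[C@H](Cc2ccccc2)CO1 | starting material
25 | 3-(tert-butyldimethylsilyloxy)propanoic pivalic anhydride | CC(C)(C)[Si](C)(C)OCCC(=O)OC(=O)C(C)(C)C | intermediate
26 | (R)-4-benzyl-3-[3-(tert-butyldimethylsilyloxy)propanoyl]oxazolidin-2-one | CC(C)(C)[Si](C)(C)OCCC(=O)N1[C@H](Cc2ccccc2)COC1=O | intermediate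
27 | hexanal | CCCCCC=O | starting material
28 | (Z)-dibutylboron enolate of 26 | CCCCB(CCCC)O/C(=C\CO[Si](C)(C)C(C)(C)C)N1[C@H](Cc2ccccc2)COC1=O | intermediate
29 | (R)-4-benzyl-3-[(2R,3S)-2-(tert-butyldimethylsilyloxymethyl)-3-hydroxyoctanoyl]oxazolidin-2-one | CCCCC[C@H](O)[C@@H](CO[Si](C)(C)C(C)(C)C)C(=O)N1[C@H](Cc2ccccc2)COC1=O | intermediate
30 | (2R,3S)-2-(tert-butyldimethylsilyloxymethyl)-3-hydroxy-N-methoxy-N-methyloctanamide | CCCCC[C@H](O)[C@@H](CO[Si](C)(C)C(C)(C)C)C(=O)N(C)OC | intermediate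
31 | (5R,6S)-5-(tert-butyldimethylsilyloxymethyl)-6-hydroxy-2-methylundec-1-en-4-one | CCCCC[C@H](O)[C@@H](CO[Si](C)(C)C(C)(C)C)C(=O)CC(C)=C | intermediate
32 | (4R,5R,6S)-5-(tert-butyldimethylsilyloxymethyl)-2-methylundec-1-ene-4,6-diol | CCCCC[C@H](O)[C@@H](CO[Si](C)(C)C(C)(C)C)[C@H](O)CC(C)=C | intermediate
33 | 4-methoxybenzylidene acetal of 32 (all-cis 1,3-dioxane: aryl, pentyl, CH2OTBS and 2-methylallyl on one face) | CC(=C)C[C@H]1O[C@@H](c2ccc(OC)cc2)O[C@@H](CCCCC)[C@H]1CO[Si](C)(C)C(C)(C)C | intermediate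
34 | C1–C6 methyl ketone (acetonyl group in place of 2-methylallyl in 33) | CC(=O)C[C@H]1O[C@@H](c2ccc(OC)cc2)O[C@@H](CCCCC)[C@H]1CO[Si](C)(C)C(C)(C)C | intermediate
35 | dibutylboron enolate of 34 | CCCCB(CCCC)OC(=C)C[C@H]1O[C@@H](c2ccc(OC)cc2)O[C@@H](CCCCC)[C@H]1CO[Si](C)(C)C(C)(C)C | intermediate
36 | aldol adduct (C7 hydroxyl, C5 ketone, C1'/C3 acetal, C1 OTBS, C15 iodide; TBS at C9, C11, C12, C13) | I/C=C(\C)[C@H](O[Si](C)(C)C(C)(C)C)[C@@H](O[Si](C)(C)C(C)(C)C)[C@@H](O[Si](C)(C)C(C)(C)C)C[C@H](O[Si](C)(C)C(C)(C)C)C[C@H](O)CC(=O)C[C@H]1O[C@@H](c2ccc(OC)cc2)O[C@@H](CCCCC)[C@H]1CO[Si](C)(C)C(C)(C)C | intermediate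
37 | C5/C7 syn-diol from 36 | I/C=C(\C)[C@H](O[Si](C)(C)C(C)(C)C)[C@@H](O[Si](C)(C)C(C)(C)C)[C@@H](O[Si](C)(C)C(C)(C)C)C[C@H](O[Si](C)(C)C(C)(C)C)C[C@H](O)C[C@H](O)C[C@H]1O[C@@H](c2ccc(OC)cc2)O[C@@H](CCCCC)[C@H]1CO[Si](C)(C)C(C)(C)C | intermediate
38 | C5, C7 bis-TBS ether of 37 | I/C=C(\C)[C@H](O[Si](C)(C)C(C)(C)C)[C@@H](O[Si](C)(C)C(C)(C)C)[C@@H](O[Si](C)(C)C(C)(C)C)C[C@H](O[Si](C)(C)C(C)(C)C)C[C@H](O[Si](C)(C)C(C)(C)C)C[C@H](O[Si](C)(C)C(C)(C)C)C[C@H]1O[C@@H](c2ccc(OC)cc2)O[C@@H](CCCCC)[C@H]1CO[Si](C)(C)C(C)(C)C | intermediate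
39 | triol (free OH at C1, C1', C3; TBS at C5, C7, C9, C11, C12, C13; C15 iodide) | I/C=C(\C)[C@H](O[Si](C)(C)C(C)(C)C)[C@@H](O[Si](C)(C)C(C)(C)C)[C@@H](O[Si](C)(C)C(C)(C)C)C[C@H](O[Si](C)(C)C(C)(C)C)C[C@H](O[Si](C)(C)C(C)(C)C)C[C@H](O[Si](C)(C)C(C)(C)C)C[C@@H](O)[C@H](CO)[C@@H](O)CCCCC | intermediate
40 | C1 carboxylic acid with free C1' and C3 hydroxyls | I/C=C(\C)[C@H](O[Si](C)(C)C(C)(C)C)[C@@H](O[Si](C)(C)C(C)(C)C)[C@@H](O[Si](C)(C)C(C)(C)C)C[C@H](O[Si](C)(C)C(C)(C)C)C[C@H](O[Si](C)(C)C(C)(C)C)C[C@H](O[Si](C)(C)C(C)(C)C)C[C@@H](O)[C@H](C(=O)O)[C@@H](O)CCCCC | intermediate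
41 | TBS ester of 42 | I/C=C(\C)[C@H](O[Si](C)(C)C(C)(C)C)[C@@H](O[Si](C)(C)C(C)(C)C)[C@@H](O[Si](C)(C)C(C)(C)C)C[C@H](O[Si](C)(C)C(C)(C)C)C[C@H](O[Si](C)(C)C(C)(C)C)C[C@H](O[Si](C)(C)C(C)(C)C)C[C@@H](O[Si](C)(C)C(C)(C)C)[C@H](C(=O)O[Si](C)(C)C(C)(C)C)[C@@H](O[Si](C)(C)C(C)(C)C)CCCCC | intermediate
42 | C1 acid, octa-TBS (C1', C3, C5, C7, C9, C11, C12, C13), C15 iodide | I/C=C(\C)[C@H](O[Si](C)(C)C(C)(C)C)[C@@H](O[Si](C)(C)C(C)(C)C)[C@@H](O[Si](C)(C)C(C)(C)C)C[C@H](O[Si](C)(C)C(C)(C)C)C[C@H](O[Si](C)(C)C(C)(C)C)C[C@H](O[Si](C)(C)C(C)(C)C)C[C@@H](O[Si](C)(C)C(C)(C)C)[C@H](C(=O)O)[C@@H](O[Si](C)(C)C(C)(C)C)CCCCC | intermediate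
43 | 3,4-di-O-acetyl-L-fucal [(2S,3R,4S)-2-methyl-3,4-dihydro-2H-pyran-3,4-diyl diacetate] | C[C@@H]1OC=C[C@H](OC(C)=O)[C@@H]1OC(C)=O | starting material
44 | L-fucal | C[C@@H]1OC=C[C@H](O)[C@@H]1O | intermediate
45 | 3-O-acetyl-L-fucal | C[C@@H]1OC=C[C@H](OC(C)=O)[C@@H]1O | intermediate
46 | 3-O-acetyl-4-O-(tert-butyldimethylsilyl)-L-fucal | C[C@@H]1OC=C[C@H](OC(C)=O)[C@@H]1O[Si](C)(C)C(C)(C)C | intermediate
47 | (2E,4S,5S)-4-(tert-butyldimethylsilyloxy)-5-hydroxyhex-2-enal | C[C@H](O)[C@@H](O[Si](C)(C)C(C)(C)C)/C=C/C=O | intermediate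
48 | (2E,4E,6S,7S)-6-(tert-butyldimethylsilyloxy)-7-hydroxyocta-2,4-dienal | C[C@H](O)[C@@H](O[Si](C)(C)C(C)(C)C)/C=C/C=C/C=O | intermediate
49 | (2S,3S,4E,6E,8E)-3-(tert-butyldimethylsilyloxy)-9-iodonona-4,6,8-trien-2-ol | C[C@H](O)[C@@H](O[Si](C)(C)C(C)(C)C)/C=C/C=C/C=C/I | intermediate
50 | mixed anhydride of 42 with 2,4,6-trichlorobenzoic acid | I/C=C(\C)[C@H](O[Si](C)(C)C(C)(C)C)[C@@H](O[Si](C)(C)C(C)(C)C)[C@@H](O[Si](C)(C)C(C)(C)C)C[C@H](O[Si](C)(C)C(C)(C)C)C[C@H](O[Si](C)(C)C(C)(C)C)C[C@H](O[Si](C)(C)C(C)(C)C)C[C@@H](O[Si](C)(C)C(C)(C)C)[C@H](C(=O)OC(=O)c1c(Cl)cc(Cl)cc1Cl)[C@@H](O[Si](C)(C)C(C)(C)C)CCCCC | intermediate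
51 | seco ester diiodide (ester C1–O25; iodides at C15 and C18; nine TBS ethers) | I/C=C(\C)[C@H](O[Si](C)(C)C(C)(C)C)[C@@H](O[Si](C)(C)C(C)(C)C)[C@@H](O[Si](C)(C)C(C)(C)C)C[C@H](O[Si](C)(C)C(C)(C)C)C[C@H](O[Si](C)(C)C(C)(C)C)C[C@H](O[Si](C)(C)C(C)(C)C)C[C@@H](O[Si](C)(C)C(C)(C)C)[C@H](C(=O)O[C@@H](C)[C@@H](O[Si](C)(C)C(C)(C)C)/C=C/C=C/C=C/I)[C@@H](O[Si](C)(C)C(C)(C)C)CCCCC | intermediate
52 | (E)-1,2-bis(tributylstannyl)ethene | CCCC[Sn](CCCC)(CCCC)/C=C/[Sn](CCCC)(CCCC)CCCC | starting material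
53 | nona-TBS ether of the target (TBS on O1', O3, O5, O7, O9, O11, O12, O13, O24) | CCCCC[C@H](O[Si](C)(C)C(C)(C)C)[C@H]1C(=O)O[C@@H](C)[C@@H](O[Si](C)(C)C(C)(C)C)/C=C/C=C/C=C/C=C/C=C(\C)[C@H](O[Si](C)(C)C(C)(C)C)[C@@H](O[Si](C)(C)C(C)(C)C)[C@@H](O[Si](C)(C)C(C)(C)C)C[C@H](O[Si](C)(C)C(C)(C)C)C[C@H](O[Si](C)(C)C(C)(C)C)C[C@H](O[Si](C)(C)C(C)(C)C)C[C@H]1O[Si](C)(C)C(C)(C)C | intermediate
54 | CNP0296784.1, the 26-membered pentaene macrolide (1'S,2R,3R,5S,7R,9R,11S,12S,13S,24S,25S; 14E,16E,18E,20E,22E) | CCCCC[C@H](O)[C@H]1C(=O)O[C@@H](C)[C@@H](O)/C=C/C=C/C=C/C=C/C=C(\C)[C@H](O)[C@@H](O)[C@@H](O)C[C@H](O)C[C@H](O)C[C@H](O)C[C@H]1O | target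

**Totals.** Total step count: 38. Longest linear sequence: 23 steps (steps 1, 3–15, 24–29, 36–38).

**Steps most likely to fail**

Step 37. The double coupling may stop after the first, intermolecular Stille event or turn to oligomerisation, because the ring-closing coupling at the hindered trisubstituted iodide C15 is slow, and the long reaction time may isomerise the polyene. The fallback sets out from 49 and replaces the one-pot double coupling by a stepwise sequence with a conventional ring closure. A single Stille coupling of 49 with an excess of 52 (PdCl2(MeCN)2, DMF, rt) would give the tetraenylstannane alcohol F1. Yamaguchi acylation of F1 with 42 (through 50, as in step 36) would give the iodide–stannane seco ester F2. Intramolecular Stille coupling of F2 (Pd2(dba)3, AsPh3, iPr2NEt, DMF/THF, high dilution) would come back to the route at 53.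

Step 36. Acylation of the hindered secondary C25 hydroxyl by the α-branched, doubly β-silyloxylated acid may be slow, and ketene formation may then epimerise C2 or eliminate silanol. The fallback sets out from 42 and makes the ester bond last, as a ring closure. Stille coupling of 42 with an excess of 52 would give the dienylstannane acid F3, and a second Stille coupling with 49 would give the pentaene seco hydroxy acid F4. Shiina macrolactonisation of F4 (2-methyl-6-nitrobenzoic anhydride, DMAP, toluene, high dilution) would come back to the route at 53.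

Step 10. Facial selectivity in the addition to the ring-opened lactol may be insufficient if chelate and Felkin pathways compete, or if ring opening is slow. The fallback sets out from 13 and sets C13 by catalyst control at the ketone stage. Oxidation (Ag2CO3 on Celite, toluene, reflux) would give the lactone F5. Aminolysis with AlMe3/MeNH(OMe)·HCl would give the hydroxy Weinreb amide F6, and HC≡CMgBr would give the hydroxy ynone F7 (in equilibrium with its cyclic hemiketal). Noyori asymmetric transfer hydrogenation of F7 (RuCl(p-cymene)[(R,R)-TsDPEN], iPrOH; the catalyst enantiomer that gives the (S)-carbinol, expected to be (R,R)) would come back to the route at 14.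

Further compounds
F1 | step 37 | tetraenylstannane alcohol (2S,3S,4E,6E,8E,10E)-3-(tert-butyldimethylsilyloxy)-11-(tributylstannyl)undeca-4,6,8,10-tetraen-2-ol | C[C@H](O)[C@@H](O[Si](C)(C)C(C)(C)C)/C=C/C=C/C=C/C=C/[Sn](CCCC)(CCCC)CCCC
F2 | step 37 | iodide–stannane seco ester (ester C1–O25; iodide at C15; stannane at C16) | I/C=C(\C)[C@H](O[Si](C)(C)C(C)(C)C)[C@@H](O[Si](C)(C)C(C)(C)C)[C@@H](O[Si](C)(C)C(C)(C)C)C[C@H](O[Si](C)(C)C(C)(C)C)C[C@H](O[Si](C)(C)C(C)(C)C)C[C@H](O[Si](C)(C)C(C)(C)C)C[C@@H](O[Si](C)(C)C(C)(C)C)[C@H](C(=O)O[C@@H](C)[C@@H](O[Si](C)(C)C(C)(C)C)/C=C/C=C/C=C/C=C/[Sn](CCCC)(CCCC)CCCC)[C@@H](O[Si](C)(C)C(C)(C)C)CCCCC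
F3 | step 36 | dienylstannane acid (stannane at C17; C1 acid; octa-TBS) | CCCC[Sn](CCCC)(CCCC)/C=C/C=C(\C)[C@H](O[Si](C)(C)C(C)(C)C)[C@@H](O[Si](C)(C)C(C)(C)C)[C@@H](O[Si](C)(C)C(C)(C)C)C[C@H](O[Si](C)(C)C(C)(C)C)C[C@H](O[Si](C)(C)C(C)(C)C)C[C@H](O[Si](C)(C)C(C)(C)C)C[C@@H](O[Si](C)(C)C(C)(C)C)[C@H](C(=O)O)[C@@H](O[Si](C)(C)C(C)(C)C)CCCCC
F4 | step 36 | pentaene seco hydroxy acid (free C25 hydroxyl and C1 acid; nine TBS ethers) | C[C@H](O)[C@@H](O[Si](C)(C)C(C)(C)C)/C=C/C=C/C=C/C=C/C=C(\C)[C@H](O[Si](C)(C)C(C)(C)C)[C@@H](O[Si](C)(C)C(C)(C)C)[C@@H](O[Si](C)(C)C(C)(C)C)C[C@H](O[Si](C)(C)C(C)(C)C)C[C@H](O[Si](C)(C)C(C)(C)C)C[C@H](O[Si](C)(C)C(C)(C)C)C[C@@H](O[Si](C)(C)C(C)(C)C)[C@H](C(=O)O)[C@@H](O[Si](C)(C)C(C)(C)C)CCCCC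
F5 | step 10 | 4,6,7-trideoxy-2,3-di-O-(2-naphthylmethyl)-D-lyxo-hept-6-enono-1,5-lactone | O=C1[C@@H](OCc2ccc3ccccc3c2)[C@@H](OCc2ccc3ccccc3c2)C[C@H](O1)C=C
F6 | step 10 | hydroxy Weinreb amide (C13 amide; free C9 hydroxyl; NAP at O11, O12) | CON(C)C(=O)[C@@H](OCc1ccc2ccccc2c1)[C@@H](OCc1ccc2ccccc2c1)C[C@H](O)C=C
F7 | step 10 | hydroxy ynone (C13 ketone; free C9 hydroxyl; NAP at O11, O12) | C#CC(=O)[C@@H](OCc1ccc2ccccc2c1)[C@@H](OCc1ccc2ccccc2c1)C[C@H](O)C=C
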